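**Plan**

Retrosynthesis: the C3 hydroxyl (dioxirane oxidation of a flavone) and the phenol protection are removed first. Ring C is then cut at C4a–C4, C4–C3 and O1–C2 into an aryl iodide, carbon monoxide and an aryl acetylene. Next the C8–CH2 bond of the methylene bridge is cut (quinone methide from a ring A Mannich base plus the dihydrochalcone), and last the aryl–acyl bond of the dihydrochalcone.
Enabling feature: ring A carries oxygen at C5, C7 and C8a, so C4a lies between two oxygen-bearing carbons. In the mirror-symmetric ring A building block (a 5-benzyloxyresorcinol with the future bridge carbon, as a formyl group, between its two hydroxyls) the two free ring carbons are equivalent. One iodination therefore gives a single iodide, and the only free hydroxyl beside the iodine is the one next to the bridge-bearing carbon; this fixes O1/C8a, the bridge at C8 and the benzyl ether on O5.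
Forward order: the ring A fragment (O-benzylation, iodination, Mannich base) and the dihydrochalcone (C-acylation, O-methylation) are made separately and joined through the CH2 bridge. Ring C is then closed in one three-component step, C3 is oxygenated on the acetylated flavone, and the acetates and the benzyl ether are removed last.
Stereochemistry: the target has no stereocentre; the only stereogenic intermediate is a racemic epoxide that is opened in the same flask.

Key step: step 7

Remark: the 4-hydroxyphenyl oxygen of the dihydrochalcone is carried unprotected up to the key step and acetylated afterwards. Flavone numbering is used for rings A and C, primed numbers for the acyl-bearing ring of the dihydrochalcone.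

**Route**

Step 1
Reactants: 1 2,4,6-trihydroxybenzaldehyde
Product: 2 4-(benzyloxy)-2,6-dihydroxybenzaldehyde
Conditions: BnBr (1.0 equiv), NaHCO3 (1.2 equiv), DMF, 40 °C
Reagents that add atoms: benzyl bromide, BrCc1ccccc1
Why: Williamson ether synthesis in which hydrogencarbonate ionises only the 4-hydroxyl, the most acidic of the three (para to the formyl group) and the one not hydrogen-bonded to the formyl oxygen, so one equivalent of benzyl bromide should alkylate that oxygen selectively.

Step 2
Reactants: 2 4-(benzyloxy)-2,6-dihydroxybenzaldehyde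
Product: 3 4-(benzyloxy)-2,6-dihydroxy-3-iodobenzaldehyde
Conditions: NIS (1.0 equiv), DMF, −20 → 0 °C, dark
Reagents that add atoms: N-iodosuccinimide, O=C1CCC(=O)N1I
Why: Electrophilic aromatic iodination; the two free ring carbons of symmetric 2 are equivalent (each ortho to a hydroxyl and the benzyl ether, para to the other hydroxyl), so one equivalent of reagent should give a single mono-iodide, with the formyl group tempering the ring against a second iodination.

Step 3
Reactants: 3 4-(benzyloxy)-2,6-dihydroxy-3-iodobenzaldehyde
Product: 5 5-(benzyloxy)-2-[(dimethylamino)methyl]-4-iodobenzene-1,3-diol, via iminium phenolate 4 (not isolated)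
Conditions: Me2NH (2 M in THF, 3 equiv), MeOH, 0 °C → rt; then NaBH4, 0 °C; work-up at pH 7
Reagents that add atoms: dimethylamine, CNC
Why: Reductive amination; the ortho-hydroxy aldehyde condenses with the secondary amine to the iminium phenolate 4, which NaBH4 should reduce in the cold to the phenolic Mannich base without touching the aryl iodide or the benzyl ether.

Step 4
Reactants: 6 2-methylphloroglucinol; 7 3-(4-hydroxyphenyl)propanoic acid
Product: 8 3-(4-hydroxyphenyl)-1-(2,4,6-trihydroxy-3-methylphenyl)propan-1-one
Conditions: BF3·OEt2 (neat), 85 °C; then aq. NaOAc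
Reagents that add atoms: none
Why: BF3-mediated Friedel–Crafts acylation of a phloroglucinol by a free carboxylic acid; the two open positions of 6 are equivalent and each is activated by three hydroxyls, and the first acyl group deactivates the ring toward a second acylation.

Step 5
Reactants: 8 3-(4-hydroxyphenyl)-1-(2,4,6-trihydroxy-3-methylphenyl)propan-1-one
Product: 9 1-(2,6-dihydroxy-4-methoxy-3-methylphenyl)-3-(4-hydroxyphenyl)propan-1-one
Conditions: Me2SO4 (1.0 equiv), K2CO3 (1.0 equiv), acetone, rt
Reagents that add atoms: dimethyl sulfate, COS(=O)(=O)OC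
Why: Site-selective Williamson O-methylation; one equivalent of carbonate ionises the 4'-hydroxyl (para to the ketone, most acidic), while both ortho hydroxyls are engaged with the carbonyl group and the 4-hydroxyphenyl group is far less acidic, so the 4'-methyl ether should be the main product.

Step 6
Reactants: 5 5-(benzyloxy)-2-[(dimethylamino)methyl]-4-iodobenzene-1,3-diol; 9 1-(2,6-dihydroxy-4-methoxy-3-methylphenyl)-3-(4-hydroxyphenyl)propan-1-one
Product: 11 1-(3-{[4-(benzyloxy)-2,6-dihydroxy-3-iodophenyl]methyl}-2,6-dihydroxy-4-methoxy-5-methylphenyl)-3-(4-hydroxyphenyl)propan-1-one, via ortho-quinone methide 10 (not isolated)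
Conditions: 1,4-dioxane, 90 °C, argon stream (9 in twofold excess)
Reagents that add atoms: none
Why: Ortho-quinone methide alkylation from a phenolic Mannich base; on heating 5 loses dimethylamine to give 10, and 9, the most acidic partner and therefore present as its amine-paired phenolate, adds through its only unsubstituted ring carbon (C5') to the exocyclic methylene in a Michael-type step, after which both rings rearomatise.

Step 7
Reactants: 11 1-(3-{[4-(benzyloxy)-2,6-dihydroxy-3-iodophenyl]methyl}-2,6-dihydroxy-4-methoxy-5-methylphenyl)-3-(4-hydroxyphenyl)propan-1-one; 12 4-ethynylanisole; 13 carbon monoxide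
Product: 16 5-(benzyloxy)-8-({2,4-dihydroxy-3-[3-(4-hydroxyphenyl)propanoyl]-6-methoxy-5-methylphenyl}methyl)-7-hydroxy-2-(4-methoxyphenyl)-4H-chromen-4-one, via aryl ynone 14 (not isolated), via diethylamino enone 15 (not isolated)
Conditions: PdCl2(PPh3)2 (5 mol %), 13 (10 bar), 12 (2 equiv), Et2NH/DMF (1:1), 70 °C
Reagents that add atoms: none
Why: Zerovalent palladium, formed in situ from PdCl2(PPh3)2, inserts into the C–I bond of 11, carbon monoxide inserts to give the aroylpalladium iodide, and alkynylation by amine-deprotonated 12 with reductive elimination gives ynone 14; Et2NH then adds to 14 to give enaminone 15, whose ortho hydroxyl attacks the amine-bearing carbon and expels the amine. The closest known reaction is the palladium-catalysed carbonylative Sonogashira annulation of ortho-iodophenols with terminal alkynes in a secondary amine, which gives flavones. Ring C closes in the 6-endo mode (6-endo-trig addition–elimination on 15, formally 6-endo-dig on 14), forming C4a–C4, C4–C3 and O1–C2. No stereocentre is created. The step needs flavone over aurone selectivity, which the secondary amine secures by turning the ynone into the enaminone before the phenol can close 5-exo. It also needs closure toward C8a and not C5, which is secured because the only free hydroxyl ortho to the new acyl group is the one next to the bridge (the other ortho oxygen is the benzyl ether); the remaining phenols should be tolerated because the alkyne and the large excess of Et2NH outcompete phenolate for the acylpalladium species.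

Step 8
Reactants: 16 5-(benzyloxy)-8-({2,4-dihydroxy-3-[3-(4-hydroxyphenyl)propanoyl]-6-methoxy-5-methylphenyl}methyl)-7-hydroxy-2-(4-methoxyphenyl)-4H-chromen-4-one
Product: 17 tetraacetate of 16 (acetyl on O-7, on both phenolic oxygens flanking the propanoyl group, and on the 4-hydroxyphenyl oxygen)
Conditions: Ac2O, pyridine, DMAP (cat.), CH2Cl2, rt
Reagents that add atoms: acetic anhydride, CC(=O)OC(C)=O
Why: DMAP-catalysed O-acetylation should mask all four phenols, including the two hindered ones beside the ketone, so that no free phenol meets the dioxirane in the next step.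

Step 9
Reactants: 17 tetraacetate of 16
Product: 19 3-hydroxy derivative of 17 (3-hydroxyflavone tetraacetate), via flavone 2,3-epoxide 18 (not isolated)
Conditions: DMDO (acetone solution, excess), CH2Cl2, 0 °C → rt; then TsOH·H2O (cat.), CH2Cl2, rt
Reagents that add atoms: dimethyldioxirane, CC1(C)OO1
Why: Dioxirane epoxidation of the enol-ether-like C2=C3 bond of a 5-O-protected flavone, then acid-catalysed opening at C2 (cation stabilised by O1 and the anisyl ring) and loss of H-3, a known flavone-to-flavonol sequence; the epoxide is racemic and both of its stereocentres vanish on re-aromatisation of the pyranone.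

Step 10
Reactants: 19 3-hydroxyflavone tetraacetate
Product: 20 5-(benzyloxy)-3,7-dihydroxy-8-({2,4-dihydroxy-3-[3-(4-hydroxyphenyl)propanoyl]-6-methoxy-5-methylphenyl}methyl)-2-(4-methoxyphenyl)-4H-chromen-4-one
Conditions: HCl (1.25 M in MeOH), THF, rt → 40 °C
Reagents that add atoms: none
Why: Acid-catalysed methanolysis (transesterification) of the four aryl acetates; acid is preferred to base so that the air-sensitive flavonol phenolate and base-induced cleavage of the methylene bridge are avoided, and the benzyl ether should survive dilute methanolic HCl.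

Step 11
Reactants: 20 5-O-benzyl ether of the target
Product: 21 4'''-hydroxytrianguletin
Conditions: H2 (1 atm), 10% Pd/C, THF/MeOH, rt
Reagents that add atoms: none
Why: Hydrogenolysis of the benzyl aryl ether under neutral conditions; the pyranone double bond, the hindered chelated aryl ketone and the diarylmethane should not be reduced at atmospheric pressure.

**Compound list**

1 | 2,4,6-trihydroxybenzaldehyde | O=Cc1c(O)cc(O)cc1O | starting material
2 | 4-(benzyloxy)-2,6-dihydroxybenzaldehyde | O=Cc1c(O)cc(OCc2ccccc2)cc1O | intermediate
3 | 4-(benzyloxy)-2,6-dihydroxy-3-iodobenzaldehyde | O=Cc1c(O)cc(OCc2ccccc2)c(I)c1O | intermediate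
4 | iminium phenolate from 3 and dimethylamine: {[4-(benzyloxy)-6-hydroxy-5-iodo-2-oxidophenyl]methylidene}dimethylammonium | C[N+](C)=Cc1c([O-])cc(OCc2ccccc2)c(I)c1O | intermediate (not isolated)
5 | 5-(benzyloxy)-2-[(dimethylamino)methyl]-4-iodobenzene-1,3-diol | CN(C)Cc1c(O)cc(OCc2ccccc2)c(I)c1O | intermediate
6 | 2-methylphloroglucinol (2-methylbenzene-1,3,5-triol) | Cc1c(O)cc(O)cc1O | starting material
7 | 3-(4-hydroxyphenyl)propanoic acid | OC(=O)CCc1ccc(O)cc1 | starting material
8 | 3-(4-hydroxyphenyl)-1-(2,4,6-trihydroxy-3-methylphenyl)propan-1-one | Cc1c(O)cc(O)c(C(=O)CCc2ccc(O)cc2)c1O | intermediate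
9 | 1-(2,6-dihydroxy-4-methoxy-3-methylphenyl)-3-(4-hydroxyphenyl)propan-1-one | COc1cc(O)c(C(=O)CCc2ccc(O)cc2)c(O)c1C | intermediate
10 | ortho-quinone methide: 3-(benzyloxy)-5-hydroxy-2-iodo-6-methylidenecyclohexa-2,4-dien-1-one | C=C1C(=O)C(I)=C(OCc2ccccc2)C=C1O | intermediate (not isolated)
11 | 1-(3-{[4-(benzyloxy)-2,6-dihydroxy-3-iodophenyl]methyl}-2,6-dihydroxy-4-methoxy-5-methylphenyl)-3-(4-hydroxyphenyl)propan-1-one | COc1c(C)c(O)c(C(=O)CCc2ccc(O)cc2)c(O)c1Cc1c(O)cc(OCc2ccccc2)c(I)c1O | intermediate
12 | 4-ethynylanisole (1-ethynyl-4-methoxybenzene) | COc1ccc(C#C)cc1 | starting material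
13 | carbon monoxide | [C-]#[O+] | starting material
14 | aryl ynone: 1-[6-(benzyloxy)-3-({2,4-dihydroxy-3-[3-(4-hydroxyphenyl)propanoyl]-6-methoxy-5-methylphenyl}methyl)-2,4-dihydroxyphenyl]-3-(4-methoxyphenyl)prop-2-yn-1-one | COc1ccc(C#CC(=O)c2c(OCc3ccccc3)cc(O)c(Cc3c(O)c(C(=O)CCc4ccc(O)cc4)c(O)c(C)c3OC)c2O)cc1 | intermediate (not isolated)
15 | diethylamino enone: (E)-3-(diethylamino)-3-(4-methoxyphenyl)prop-2-en-1-one bearing the same aryl group as 14 on C1 (E drawn; the push–pull double bond isomerises freely) | CCN(CC)/C(=C/C(=O)c1c(OCc2ccccc2)cc(O)c(Cc2c(O)c(C(=O)CCc3ccc(O)cc3)c(O)c(C)c2OC)c1O)c1ccc(OC)cc1 | intermediate (not isolated)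
16 | 5-(benzyloxy)-8-({2,4-dihydroxy-3-[3-(4-hydroxyphenyl)propanoyl]-6-methoxy-5-methylphenyl}methyl)-7-hydroxy-2-(4-methoxyphenyl)-4H-chromen-4-one | COc1ccc(-c2cc(=O)c3c(OCc4ccccc4)cc(O)c(Cc4c(O)c(C(=O)CCc5ccc(O)cc5)c(O)c(C)c4OC)c3o2)cc1 | intermediate
17 | tetraacetate of 16 (O-7, both phenols beside the propanoyl group, 4-hydroxyphenyl oxygen) | COc1ccc(-c2cc(=O)c3c(OCc4ccccc4)cc(OC(C)=O)c(Cc4c(OC(C)=O)c(C(=O)CCc5ccc(OC(C)=O)cc5)c(OC(C)=O)c(C)c4OC)c3o2)cc1 | intermediate
18 | racemic 2,3-epoxide of 17 (oxirane cis-fused across C2–C3 of the pyranone; one enantiomer drawn) | O=C1[C@@H]2O[C@]2(c2ccc(OC)cc2)Oc2c(Cc3c(OC(C)=O)c(C(=O)CCc4ccc(OC(C)=O)cc4)c(OC(C)=O)c(C)c3OC)c(OC(C)=O)cc(OCc3ccccc3)c12 | intermediate (not isolated)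
19 | 3-hydroxy derivative of 17 (3-hydroxyflavone tetraacetate) | COc1ccc(-c2oc3c(Cc4c(OC(C)=O)c(C(=O)CCc5ccc(OC(C)=O)cc5)c(OC(C)=O)c(C)c4OC)c(OC(C)=O)cc(OCc4ccccc4)c3c(=O)c2O)cc1 | intermediate
20 | 5-(benzyloxy)-3,7-dihydroxy-8-({2,4-dihydroxy-3-[3-(4-hydroxyphenyl)propanoyl]-6-methoxy-5-methylphenyl}methyl)-2-(4-methoxyphenyl)-4H-chromen-4-one | COc1ccc(-c2oc3c(Cc4c(O)c(C(=O)CCc5ccc(O)cc5)c(O)c(C)c4OC)c(O)cc(OCc4ccccc4)c3c(=O)c2O)cc1 | intermediate
21 | 4'''-hydroxytrianguletin | COc1ccc(-c2oc3c(Cc4c(O)c(C(=O)CCc5ccc(O)cc5)c(O)c(C)c4OC)c(O)cc(O)c3c(=O)c2O)cc1 | target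

**Count and risks**

Total step count: 11. Longest linear sequence: 9 steps (steps 1, 2, 3, 6, 7, 8, 9, 10, 11; the dihydrochalcone branch, steps 4 and 5, joins at step 6).

Step 7 (key step). Oxidative addition into a C–I bond flanked by two oxygen substituents on an electron-rich ring may be slow. Reductive loss of iodine, capture of the acylpalladium species by Et2NH, or heterolysis of the methylene bridge in warm amine could then take over. The fallback closes ring C before the bridge exists; it sets out from 3 and rejoins the route at 16. The same carbonylative annulation (PdCl2(PPh3)2, Et2NH, 12, 13) is run on iodoaldehyde 3, a smaller iodide made less electron-rich by the formyl group and carrying no labile bridge. Closure through the only free ortho hydroxyl should give 5-(benzyloxy)-7-hydroxy-2-(4-methoxyphenyl)-4-oxo-4H-chromene-8-carbaldehyde F1. F1 is then joined to 9 by reductive Friedel–Crafts alkylation (Et3SiH, CF3CO2H, CH2Cl2, 0 °C), in which C5' of 9 adds to the protonated aldehyde and the silane reduces the resulting diarylmethyl cation, giving 16. Ring A is by then part of an electron-poor chromenone and cannot compete as a nucleophile.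

Step 6. The quinone methide 10 may be captured by the resorcinol ring of a second molecule of 5 or of product 11 instead of by 9, giving oligomers. The new C–C bond may also reopen on prolonged heating, or iodine may be lost. The fallback forms the bridge under acid before iodine is present; it sets out from 2 (together with 9) and rejoins the route at 11. Aldehyde 2 and an excess of 9 are combined in CF3CO2H/CH2Cl2 at 0 °C and Et3SiH is added last (reductive Friedel–Crafts alkylation). This should give 1-(3-{[4-(benzyloxy)-2,6-dihydroxyphenyl]methyl}-2,6-dihydroxy-4-methoxy-5-methylphenyl)-3-(4-hydroxyphenyl)propan-1-one F2. One equivalent of N-iodosuccinimide at −40 °C then iodinates one of the two equivalent ring A positions of F2 to give 11.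

Step 5. Alkylation may occur at the 6'-oxygen or at the 4-hydroxyphenyl oxygen, or twice, because four phenols compete and the 4'-hydroxyl is flanked by the C-methyl group. The fallback sets the ether pattern by directed ether cleavage instead of selective alkylation; it sets out from 8 and rejoins the route at 9. Methylation is pushed to the 4',6'-dimethyl ether (Me2SO4 2.2 equiv, K2CO3, acetone, reflux; the last chelated hydroxyl and the weakly acidic 4-hydroxyphenyl group stay free), giving 1-(2-hydroxy-4,6-dimethoxy-3-methylphenyl)-3-(4-hydroxyphenyl)propan-1-one F3. The methyl ether ortho to the carbonyl group is then removed by chelation-controlled cleavage with BCl3 (excess, CH2Cl2, −78 → 0 °C), which leaves the para methoxy group intact and gives 9. The regioisomeric 2',4'-dimethyl ether would converge on the same product.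

**Further compounds**

F1 | step 7 | 5-(benzyloxy)-7-hydroxy-2-(4-methoxyphenyl)-4-oxo-4H-chromene-8-carbaldehyde | COc1ccc(-c2cc(=O)c3c(OCc4ccccc4)cc(O)c(C=O)c3o2)cc1
F2 | step 6 | 1-(3-{[4-(benzyloxy)-2,6-dihydroxyphenyl]methyl}-2,6-dihydroxy-4-methoxy-5-methylphenyl)-3-(4-hydroxyphenyl)propan-1-one | COc1c(C)c(O)c(C(=O)CCc2ccc(O)cc2)c(O)c1Cc1c(O)cc(OCc2ccccc2)cc1O
F3 | step 5 | 1-(2-hydroxy-4,6-dimethoxy-3-methylphenyl)-3-(4-hydroxyphenyl)propan-1-one | COc1cc(OC)c(C(=O)CCc2ccc(O)cc2)c(O)c1C
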